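**Retrosynthetic overview**

1. Numbering (azulene): C1 carries the side chain, C3a the angular methyl, C4 the OAc, C5/C6 the epoxide, C8a the ring-fusion H; C2′ is the methyl-bearing sp2 carbon of the chain.
2. Last bond: C1–C2′, by Ni-catalysed decarboxylative reductive coupling of the C1 N-acyloxyphthalimide 15 with the (3E,5Z)-iododienol 19; two electrophiles are joined and both C1 epimers converge. Enabling feature: C1 is a secondary sp3 carbon of the trans-fused cyclopentane, next to C8a–H and 1,3 to the C3a methyl, so its planar radical is taken up anti to C8 and that methyl; its partner C2′ is sp2 and brings the Z geometry in from the iodide.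
3. Core 15: C8a–H by C4–OH-directed hydrogenation of the C1=C8a enoate; epoxide by C4–OH-directed epoxidation; seven-membered ring by RCM (C5=C6); C8a–C8 bond by enol triflate Negishi coupling.
4. C3a/C4 from a γ-aldol of a cyclopentanone β-ketoester dianion with acrolein, resolved by Sharpless kinetic resolution; 19 from a Z-selective iodo-Wittig reaction and MeMgBr.
5. Ring order: cyclopentane (bought) → seven-membered ring (RCM) → epoxide.

Key step: step 14

Remark: the C5–C6 oxirane is named as a 5,6-epoxy substituent; racemates 5–7 are written as both enantiomers; the minor aldol diastereomer from step 2 is assumed to be removed by chromatography before step 4; unnumbered reagents are commercial.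

**Step 1**
Reactants: 1 methyl 2-oxocyclopentane-1-carboxylate
Product: 3 methyl 3-methyl-2-oxocyclopentane-1-carboxylate, via dilithium dienolate 2 (not isolated)
Conditions: LDA (2.2 equiv), THF, 0 °C; MeI (1.05 equiv), −78 → 0 °C; AcOH quench
Reagents that add atoms: iodomethane, CI
Why: β-Ketoester dianion alkylation, in which the second-formed, more reactive γ-enolate carbon (C3) is methylated; the new centre is not controlled because it is enolised again in step 2.

**Step 2**
Reactants: 3 methyl 3-methyl-2-oxocyclopentane-1-carboxylate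
Product: 5 rac-methyl (3R*)-3-[(1R*)-1-hydroxyprop-2-en-1-yl]-3-methyl-2-oxocyclopentane-1-carboxylate, via dilithium dienolate 4 (not isolated)
Conditions: LDA (2.2 equiv), THF, −78 → −20 °C; acrolein (1.2 equiv), −78 °C, 15 min; AcOH, −78 °C; chromatography
Reagents that add atoms: acrolein, C=CC=O
Why: γ-Aldol addition of the β-ketoester dianion through a closed Zimmerman–Traxler chair (lithium bridging the C2 enolate oxygen and the aldehyde, vinyl equatorial, C3 methyl cis to the enolate oxygen) should set the quaternary C3 and the carbinol in the (3R*,1′R*) relationship; the cold acidic quench forestalls retro-aldol and C1 stays a mixture that step 3 removes.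

**Step 3**
Reactants: 5 rac-methyl (3R*)-3-[(1R*)-1-hydroxyprop-2-en-1-yl]-3-methyl-2-oxocyclopentane-1-carboxylate
Product: 7 rac-methyl (3R*)-3-[(1R*)-1-hydroxyprop-2-en-1-yl]-3-methyl-2-(trifluoromethanesulfonyloxy)cyclopent-1-ene-1-carboxylate, via sodium enolate 6 (not isolated)
Conditions: NaH (1.05 equiv), THF, 0 °C; PhNTf2 (1.1 equiv), 0 → 23 °C; 1 M HCl work-up
Reagents that add atoms: N-phenylbis(trifluoromethanesulfonimide), O=S(=O)(N(c1ccccc1)S(=O)(=O)C(F)(F)F)C(F)(F)F
Why: O-Triflation of the β-ketoester sodium enolate; one equivalent of base removes only the C1–H between the two carbonyls, so the secondary alcohol stays protonated (no retro-aldol) and only the C1=C2 enol triflate can form.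

**Step 4**
Reactants: 7 rac-methyl (3R*)-3-[(1R*)-1-hydroxyprop-2-en-1-yl]-3-methyl-2-(trifluoromethanesulfonyloxy)cyclopent-1-ene-1-carboxylate
Product: 8 methyl (3R)-3-[(1R)-1-hydroxyprop-2-en-1-yl]-3-methyl-2-(trifluoromethanesulfonyloxy)cyclopent-1-ene-1-carboxylate
Conditions: Ti(OiPr)4 (20 mol %), D-(−)-diisopropyl tartrate (30 mol %), t-BuOOH (0.6 equiv), 4 Å MS, CH2Cl2, −20 °C, run to ca. 55 % conversion
Reagents that add atoms: none
Why: Sharpless kinetic resolution of a secondary vinyl carbinol; with D-(−)-tartrate the (3S,1′S) enantiomer presents its carbinol hydrogen to the face of oxygen delivery and is epoxidised, so the (3R,1′R) alcohol should be recovered enantiopure, and the electron-poor enoate double bond does not react.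

**Step 5**
Reactants: 8 methyl (3R)-3-[(1R)-1-hydroxyprop-2-en-1-yl]-3-methyl-2-(trifluoromethanesulfonyloxy)cyclopent-1-ene-1-carboxylate
Product: 9 methyl (3S)-3-[(1R)-1-hydroxyprop-2-en-1-yl]-3-methyl-2-(3-methylbut-3-en-1-yl)cyclopent-1-ene-1-carboxylate
Conditions: (3-methylbut-3-en-1-yl)zinc bromide (3 equiv; from 4-bromo-2-methylbut-1-ene, Zn, LiCl, THF, 50 °C), PdCl2(dppf) (5 mol %), THF, 23 → 50 °C
Reagents that add atoms: (3-methylbut-3-en-1-yl)zinc bromide, C=C(C)CC[Zn]Br
Why: Negishi sp2–sp3 coupling of a β-triflyloxy enoate with a primary alkylzinc halide (dppf suppresses β-hydride elimination; the free hydroxyl only consumes part of the excess zinc reagent); no stereocentre is touched (the C3 descriptor changes by priority only).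

**Step 6**
Reactants: 9 methyl (3S)-3-[(1R)-1-hydroxyprop-2-en-1-yl]-3-methyl-2-(3-methylbut-3-en-1-yl)cyclopent-1-ene-1-carboxylate
Product: 10 methyl (3aS,4R)-4-hydroxy-3a,6-dimethyl-2,3,3a,4,7,8-hexahydroazulene-1-carboxylate
Conditions: Hoveyda–Grubbs II catalyst (5 mol %), 1,4-benzoquinone (10 mol %), toluene (5 mM), 80 °C
Reagents that add atoms: none
Why: Ring-closing metathesis between the vinyl carbinol and the 1,1-disubstituted alkene closes the seven-membered ring with the trisubstituted C5=C6 bond; the tetrasubstituted enoate is inert and benzoquinone suppresses ruthenium-hydride isomerisation of the allylic alcohol.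

**Step 7**
Reactants: 10 methyl (3aS,4R)-4-hydroxy-3a,6-dimethyl-2,3,3a,4,7,8-hexahydroazulene-1-carboxylate
Product: 11 methyl (3aS,4S,5S,6R)-5,6-epoxy-4-hydroxy-3a,6-dimethyl-2,3,3a,4,5,6,7,8-octahydroazulene-1-carboxylate
Conditions: VO(acac)2 (5 mol %), t-BuOOH (1.5 equiv), CH2Cl2, 0 → 23 °C
Reagents that add atoms: tert-butyl hydroperoxide, CC(C)(C)OO
Why: Hydroxyl-directed vanadium-catalysed epoxidation; the vanadate ester of the C4 alcohol delivers oxygen to the syn face of the cycloheptenol double bond, setting C5 and C6, and the electron-poor C1=C8a enoate is left alone.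

**Step 8**
Reactants: 11 methyl (3aS,4S,5S,6R)-5,6-epoxy-4-hydroxy-3a,6-dimethyl-2,3,3a,4,5,6,7,8-octahydroazulene-1-carboxylate
Product: 12 methyl (1S,3aS,4S,5S,6R,8aS)-5,6-epoxy-4-hydroxy-3a,6-dimethyldecahydroazulene-1-carboxylate
Conditions: [Ir(cod)(PCy3)(py)]BArF (5 mol %), H2 (1–50 bar), CH2Cl2, 23 °C
Reagents that add atoms: none
Why: Hydroxyl-directed homogeneous hydrogenation with a cationic iridium catalyst; the metal bound to the pseudo-axial C4 hydroxyl adds both hydrogens to the C1=C8a face syn to that hydroxyl and anti to the C3a methyl, which sets the trans ring fusion at C8a and places the C1 ester cis to C8 (this C1 configuration is erased in step 14).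

**Step 9**
Reactants: 12 methyl (1S,3aS,4S,5S,6R,8aS)-5,6-epoxy-4-hydroxy-3a,6-dimethyldecahydroazulene-1-carboxylate
Product: 13 (1S,3aS,4S,5S,6R,8aS)-5,6-epoxy-4-hydroxy-3a,6-dimethyldecahydroazulene-1-carboxylic acid
Conditions: LiOH·H2O (3 equiv), THF/MeOH/H2O, 0 → 23 °C; 1 M HCl to pH 3–4 at 0 °C
Reagents that add atoms: lithium hydroxide, [Li+].[OH-]
Why: Mild ester saponification (BAc2); the cis relationship of the C4 oxygen and the epoxide rules out Payne rearrangement, and the carboxyl group, trans to the C4 carbinol across the cyclopentane, cannot lactonise.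

**Step 10**
Reactants: 13 (1S,3aS,4S,5S,6R,8aS)-5,6-epoxy-4-hydroxy-3a,6-dimethyldecahydroazulene-1-carboxylic acid
Product: 14 (1S,3aS,4S,5S,6R,8aS)-4-acetoxy-5,6-epoxy-3a,6-dimethyldecahydroazulene-1-carboxylic acid
Conditions: Ac2O, pyridine, DMAP (10 mol %), CH2Cl2, 23 °C; aq. NaHCO3/THF, then pH 4
Reagents that add atoms: acetic anhydride, CC(=O)OC(C)=O; water, O
Why: DMAP-catalysed acetylation of the hindered secondary alcohol; the mixed anhydride formed at the carboxyl group is hydrolysed back to the acid in the bicarbonate work-up.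

**Step 11**
Reactants: 14 (1S,3aS,4S,5S,6R,8aS)-4-acetoxy-5,6-epoxy-3a,6-dimethyldecahydroazulene-1-carboxylic acid
Product: 15 1,3-dioxoisoindolin-2-yl (1S,3aS,4S,5S,6R,8aS)-4-acetoxy-5,6-epoxy-3a,6-dimethyldecahydroazulene-1-carboxylate
Conditions: N-hydroxyphthalimide (1.1 equiv), DIC (1.1 equiv), DMAP (10 mol %), CH2Cl2, 23 °C
Reagents that add atoms: N-hydroxyphthalimide, O=C1c2ccccc2C(=O)N1O
Why: Carbodiimide (Steglich-type) esterification gives the redox-active N-acyloxyphthalimide without touching epoxide or acetate.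

**Step 12**
Reactants: 16 ethyl (2E)-4-oxobut-2-enoate
Product: 17 ethyl (2E,4Z)-5-iodohexa-2,4-dienoate
Conditions: EtPPh3I, n-BuLi, THF, 23 °C; I2, −78 °C; NaHMDS, −20 °C; then 16, −78 → −20 °C
Reagents that add atoms: (1-iodoethylidene)triphenylphosphorane, CC(I)=P(c1ccccc1)(c1ccccc1)c1ccccc1
Why: α-Iodo Wittig olefination (Stork–Zhao type); the non-stabilised iodo-ylide adds to the aldehyde under kinetic control to give the (Z)-2-iodoalkene with iodine cis to the chain, and the (E)-enoate is not touched.

**Step 13**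
Reactants: 17 ethyl (2E,4Z)-5-iodohexa-2,4-dienoate
Product: 19 (3E,5Z)-6-iodo-2-methylhepta-3,5-dien-2-ol, via methyl ketone 18 (not isolated)
Conditions: MeMgBr (2.5 equiv), THF, −78 → 0 °C; aq. NH4Cl
Reagents that add atoms: methylmagnesium bromide, C[Mg]Br
Why: Double 1,2-addition of the Grignard reagent to the ester by way of the methyl ketone; the alkenyl iodide does not exchange with MeMgBr and both double-bond geometries are retained.

**Step 14**
Reactants: 15 1,3-dioxoisoindolin-2-yl (1S,3aS,4S,5S,6R,8aS)-4-acetoxy-5,6-epoxy-3a,6-dimethyldecahydroazulene-1-carboxylate; 19 (3E,5Z)-6-iodo-2-methylhepta-3,5-dien-2-ol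
Product: 20 (1R,3aS,4S,5S,6R,8aS)-5,6-epoxy-1-[(2Z,4E)-6-hydroxy-6-methylhepta-2,4-dien-2-yl]-3a,6-dimethyldecahydroazulen-4-yl acetate
Conditions: NiBr2·dme (10 mol %), 4,4′-di-tert-butyl-2,2′-bipyridine (12 mol %), Zn dust (2.5 equiv), 19 (1.5 equiv), DMA, 23 °C
Reagents that add atoms: none
Why: Ni-catalysed decarboxylative cross-electrophile coupling, the closest known type being the reductive coupling of N-acyloxyphthalimides with aryl and alkenyl halides: Ni(0) adds oxidatively to the C–I bond of 19 with retention, single-electron reduction of 15 expels phthalimide anion and CO2 to give the secondary C1 radical, the alkenylnickel(II) species captures it, and reductive elimination from Ni(III) forms the C1–C2′ bond while zinc returns nickel to Ni(0). No ring is closed. The only new stereocentre, C1, is set by the substrate: the planar cyclopentyl radical in the trans-fused bicycle is captured on the face anti to the vicinal C8a–C8 bond and to the 1,3-related C3a methyl (the face of C8a–H), so the (1S)-ester and any C1 epimer converge on the (1R) product. The step needs this diastereoselectivity (secured by the ring fusion and the angular methyl), retention of the 2Z,4E geometry (secured by stereoretentive oxidative addition and reductive elimination at sp2 carbon under thermal, non-photochemical conditions) and cross- over homo-coupling (secured by the different activation modes of the two electrophiles and the excess of 19). The near-neutral conditions should leave the trisubstituted epoxide, the acetate and the free tertiary allylic alcohol untouched.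

**Compound list**

1 | methyl 2-oxocyclopentane-1-carboxylate | COC(=O)C1CCCC1=O | starting material
2 | dilithium dienolate of 1 | [Li+].[Li+].COC([O-])=C1CCC=C1[O-] | intermediate
3 | methyl 3-methyl-2-oxocyclopentane-1-carboxylate (stereoisomer/enol mixture) | COC(=O)C1CCC(C)C1=O | intermediate
4 | dilithium dienolate of 3 | [Li+].[Li+].COC([O-])=C1CCC(C)=C1[O-] | intermediate
5 | rac-methyl (3R*)-3-[(1R*)-1-hydroxyprop-2-en-1-yl]-3-methyl-2-oxocyclopentane-1-carboxylate (C1 epimers) | O[C@H](C=C)[C@@]1(C)CCC(C(=O)OC)C1=O.O[C@@H](C=C)[C@]1(C)CCC(C(=O)OC)C1=O | intermediate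
6 | sodium enolate of 5 (racemate) | [Na+].O[C@H](C=C)[C@@]1(C)CCC(C(=O)OC)=C1[O-].[Na+].O[C@@H](C=C)[C@]1(C)CCC(C(=O)OC)=C1[O-] | intermediate
7 | rac-methyl (3R*)-3-[(1R*)-1-hydroxyprop-2-en-1-yl]-3-methyl-2-(trifluoromethanesulfonyloxy)cyclopent-1-ene-1-carboxylate | O[C@H](C=C)[C@@]1(C)CCC(C(=O)OC)=C1OS(=O)(=O)C(F)(F)F.O[C@@H](C=C)[C@]1(C)CCC(C(=O)OC)=C1OS(=O)(=O)C(F)(F)F | intermediate
8 | methyl (3R)-3-[(1R)-1-hydroxyprop-2-en-1-yl]-3-methyl-2-(trifluoromethanesulfonyloxy)cyclopent-1-ene-1-carboxylate | O[C@H](C=C)[C@@]1(C)CCC(C(=O)OC)=C1OS(=O)(=O)C(F)(F)F | intermediate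
9 | methyl (3S)-3-[(1R)-1-hydroxyprop-2-en-1-yl]-3-methyl-2-(3-methylbut-3-en-1-yl)cyclopent-1-ene-1-carboxylate | O[C@H](C=C)[C@@]1(C)CCC(C(=O)OC)=C1CCC(C)=C | intermediate
10 | methyl (3aS,4R)-4-hydroxy-3a,6-dimethyl-2,3,3a,4,7,8-hexahydroazulene-1-carboxylate | O[C@@H]1C=C(C)CCC2=C(C(=O)OC)CC[C@]12C | intermediate
11 | methyl (3aS,4S,5S,6R)-5,6-epoxy-4-hydroxy-3a,6-dimethyl-2,3,3a,4,5,6,7,8-octahydroazulene-1-carboxylate | O[C@@H]1[C@@H]2O[C@]2(C)CCC2=C(C(=O)OC)CC[C@]12C | intermediate
12 | methyl (1S,3aS,4S,5S,6R,8aS)-5,6-epoxy-4-hydroxy-3a,6-dimethyldecahydroazulene-1-carboxylate | O[C@@H]1[C@@H]2O[C@]2(C)CC[C@H]2[C@@H](C(=O)OC)CC[C@]12C | intermediate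
13 | (1S,3aS,4S,5S,6R,8aS)-5,6-epoxy-4-hydroxy-3a,6-dimethyldecahydroazulene-1-carboxylic acid | O[C@@H]1[C@@H]2O[C@]2(C)CC[C@H]2[C@@H](C(=O)O)CC[C@]12C | intermediate
14 | (1S,3aS,4S,5S,6R,8aS)-4-acetoxy-5,6-epoxy-3a,6-dimethyldecahydroazulene-1-carboxylic acid | CC(=O)O[C@@H]1[C@@H]2O[C@]2(C)CC[C@H]2[C@@H](C(=O)O)CC[C@]12C | intermediate
15 | 1,3-dioxoisoindolin-2-yl (1S,3aS,4S,5S,6R,8aS)-4-acetoxy-5,6-epoxy-3a,6-dimethyldecahydroazulene-1-carboxylate | CC(=O)O[C@@H]1[C@@H]2O[C@]2(C)CC[C@H]2[C@@H](C(=O)ON3C(=O)c4ccccc4C3=O)CC[C@]12C | intermediate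
16 | ethyl (2E)-4-oxobut-2-enoate | CCOC(=O)/C=C/C=O | starting material
17 | ethyl (2E,4Z)-5-iodohexa-2,4-dienoate | I/C(C)=C\C=C\C(=O)OCC | intermediate
18 | (3E,5Z)-6-iodohepta-3,5-dien-2-one | I/C(C)=C\C=C\C(C)=O | intermediate
19 | (3E,5Z)-6-iodo-2-methylhepta-3,5-dien-2-ol | I/C(C)=C\C=C\C(C)(C)O | intermediate
20 | (1R,3aS,4S,5S,6R,8aS)-5,6-epoxy-1-[(2Z,4E)-6-hydroxy-6-methylhepta-2,4-dien-2-yl]-3a,6-dimethyldecahydroazulen-4-yl acetate | CC(=O)O[C@@H]1[C@@H]2O[C@]2(C)CC[C@H]2[C@H](/C(C)=C\C=C\C(C)(C)O)CC[C@]12C | target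

**Step count**

Total: 14 steps. Longest linear sequence: 12 steps (steps 1–11, then step 14); the side-chain branch is steps 12–13.

**Steps most likely to fail, with fallbacks**

Step 8 (directed hydrogenation). The hindered tetrasubstituted enoate may reduce slowly, hydrogen may be delivered from the methyl face if coordination to the C4 hydroxyl is weak, and the cationic iridium centre may open the epoxy alcohol by Lewis-acid activation. The fallback sets out from 10, before the epoxide is present. A dissolving-metal conjugate reduction (Li, NH3, t-BuOH, THF, −78 °C) should reduce only the conjugated enoate, with the neighbouring C4 hydroxyl acting as the internal proton source for C8a on its own face. This should give methyl (3aS,4R,8aS)-4-hydroxy-3a,6-dimethyl-1,2,3,3a,4,7,8,8a-octahydroazulene-1-carboxylate F1 as a C1 epimer mixture. Hydroxyl-directed epoxidation of F1 (VO(acac)2, t-BuOOH) and separation of the (1S) epimer then returns to the route at 12.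

Step 14 (key coupling). Radical capture at C1 may be insufficiently face-selective, the alkenyl iodide may homocouple or lose its Z geometry on nickel, or the C1 radical may be reduced before capture. The fallback keeps the same bond but uses a preformed alkenylzinc in a decarboxylative Negishi-type alkenylation, a known reaction of N-acyloxyphthalimides. It sets out from 19 and 15. Silylation of 19 (TESOTf, 2,6-lutidine) gives triethyl{[(3E,5Z)-6-iodo-2-methylhepta-3,5-dien-2-yl]oxy}silane F2. Iodine–lithium exchange with retention (t-BuLi, Et2O, −78 °C) and transmetalation with ZnCl2 give chloro[(2Z,4E)-6-methyl-6-(triethylsilyloxy)hepta-2,4-dien-2-yl]zinc F3. Coupling of F3 with 15 (NiCl2·glyme, 2,2′-bipyridine, THF/DMF, 23 °C) should give (1R,3aS,4S,5S,6R,8aS)-5,6-epoxy-3a,6-dimethyl-1-[(2Z,4E)-6-methyl-6-(triethylsilyloxy)hepta-2,4-dien-2-yl]decahydroazulen-4-yl acetate F4. Buffered desilylation (TBAF, AcOH, THF, 0 °C) comes back to the route at 20.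

Step 2 (dianion aldol). Simple diastereoselection may be poor if the dianion reacts through an open rather than a closed transition state, and conjugate addition to acrolein or retro-aldol on warming may compete. The fallback sets the carbinol by hydride rather than by C–C bond formation. It sets out from 7 carried through step 3 as the diastereomer mixture. Oxidation (Dess–Martin periodinane, CH2Cl2) gives the vinyl ketone rac-methyl 3-methyl-3-(prop-2-enoyl)-2-(trifluoromethanesulfonyloxy)cyclopent-1-ene-1-carboxylate F5. Luche reduction (NaBH4, CeCl3, MeOH, −78 °C) under Felkin–Anh control (hydride anti to the C2 enol-triflate carbon, passing the methyl group) should favour the (3R*,1′R*) alcohol. This comes back to the route at 7, ahead of the resolution in step 4.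

**Further compounds**

F1 | step 8 | methyl (3aS,4R,8aS)-4-hydroxy-3a,6-dimethyl-1,2,3,3a,4,7,8,8a-octahydroazulene-1-carboxylate (C1 epimers) | O[C@@H]1C=C(C)CC[C@H]2C(C(=O)OC)CC[C@]12C
F2 | step 14 | triethyl{[(3E,5Z)-6-iodo-2-methylhepta-3,5-dien-2-yl]oxy}silane | I/C(C)=C\C=C\C(C)(C)O[Si](CC)(CC)CC
F3 | step 14 | chloro[(2Z,4E)-6-methyl-6-(triethylsilyloxy)hepta-2,4-dien-2-yl]zinc | Cl[Zn]/C(C)=C\C=C\C(C)(C)O[Si](CC)(CC)CC
F4 | step 14 | (1R,3aS,4S,5S,6R,8aS)-5,6-epoxy-3a,6-dimethyl-1-[(2Z,4E)-6-methyl-6-(triethylsilyloxy)hepta-2,4-dien-2-yl]decahydroazulen-4-yl acetate | CC(=O)O[C@@H]1[C@@H]2O[C@]2(C)CC[C@H]2[C@H](/C(C)=C\C=C\C(C)(C)O[Si](CC)(CC)CC)CC[C@]12C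
F5 | step 2 | rac-methyl 3-methyl-3-(prop-2-enoyl)-2-(trifluoromethanesulfonyloxy)cyclopent-1-ene-1-carboxylate | C=CC(=O)[C@@]1(C)CCC(C(=O)OC)=C1OS(=O)(=O)C(F)(F)F.C=CC(=O)[C@]1(C)CCC(C(=O)OC)=C1OS(=O)(=O)C(F)(F)F
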